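**Retrosynthetic overview**

1. Cycloshizukaol A 22 ⇐ bis(enol lactone) 20. Four C–O bonds (2 × C9–O, 2 × CO–OMe) are made last by double enol-lactone epoxidation and methanolysis. This C–O step sets C9/C9′ and unveils the keto esters.
2. 20 ⇐ 2 × tetraene butenolide 17 by a head-to-tail [6+6] union (C15–C11′ and C15′–C11). It is relayed through a C15–N bond to a tertiary amine catalyst (new). The lactone C–O bond locks the C11 geometry, and the 12-membered ring forms here.
3. 17 ⇐ enone 12 + methyl pyruvate: aldol addition, then enol-lactonisation (C8–O–C12 bond).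
4. 12 ⇐ bicyclic enone 7 + silyloxydiene 9: a Diels–Alder reaction builds the six-membered ring and quaternary C10, followed by Wittig methylenation and desaturation.
5. 7 ⇐ (S)-epichlorohydrin + crotylmagnesium chloride (Hodgson cyclopropanation). Ring order: cyclopropane/five-ring → six-ring → butenolide → macrocycle.

Assumption: lindenane numbering (C1–C15 as in the target; cyclopropane = C1–C2–C3, C14 = angular methyl, C15 = carbon on C4) is used for all polycyclic compounds, and β is the face carrying CH3-14.

**Route**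

Step 1
Reactants: 1 (S)-epichlorohydrin; 2 crotylmagnesium chloride
Product: 4 (2S)-2-(2-methylbut-3-en-1-yl)oxirane, via chlorohydrin 3 (not isolated)
Conditions: THF, −30 → 0 °C; then aq NaOH, rt
Reagents that add atoms: none
Why: Allylic Grignard opening of the epoxide at its CH2 with allyl transposition (SE2′), then Williamson-type closure of the chlorohydrin; the C–O stereocentre of 1 is untouched, and the methyl-bearing centre is a mixture that is erased in step 3.

Step 2
Reactants: 4 (2S)-2-(2-methylbut-3-en-1-yl)oxirane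
Product: 5 (1S,2S,5S)-4-methylbicyclo[3.1.0]hexan-2-ol
Conditions: LiTMP (2 equiv), t-BuOMe, 0 °C → rt
Reagents that add atoms: none
Why: Hodgson intramolecular cyclopropanation: trans-α-lithiation of the terminal epoxide gives a carbenoid that adds to the pendant alkene, so the epoxide stereocentre sets both ring-fusion carbons (C1 and C3 of the target).

Step 3
Reactants: 5 (1S,2S,5S)-4-methylbicyclo[3.1.0]hexan-2-ol
Product: 7 (1S,5R)-4-methylbicyclo[3.1.0]hex-3-en-2-one, via ketone 6 (not isolated)
Conditions: IBX (3 equiv), DMSO, 70 °C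
Reagents that add atoms: none
Why: IBX oxidises the alcohol and then dehydrogenates the ketone (Nicolaou IBX desaturation) on its only enolisable side, giving the β-methyl enone and removing the stereorandom methyl centre.

Step 4
Reactants: 8 methyl vinyl ketone
Product: 9 2-(tert-butyldimethylsilyloxy)buta-1,3-diene
Conditions: TBSOTf, Et3N, Et2O, 0 °C
Reagents that add atoms: tert-butyldimethylsilyl triflate CC(C)(C)[Si](C)(C)OS(=O)(=O)C(F)(F)F
Why: Soft enolisation and O-silylation of the methyl ketone gives the cross-conjugated 2-silyloxydiene.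

Step 5
Reactants: 7 (1S,5R)-4-methylbicyclo[3.1.0]hex-3-en-2-one; 9 2-(tert-butyldimethylsilyloxy)buta-1,3-diene
Product: 10 8-(tert-butyldimethylsilyloxy)-11,12,13,15-tetranorlinden-7-en-4-one
Conditions: Tf2NH (5 mol %), CH2Cl2, −78 → −40 °C
Reagents that add atoms: none
Why: Silyl-triflimide-catalysed Diels–Alder reaction of a hindered enone with "para" regiochemistry (nucleophilic diene CH2 to the β-carbon); the diene adds anti to the cyclopropane CH2, which sets quaternary C10 with CH3-14 cis to that CH2 (the cis C5–H is removed later).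

Step 6
Reactants: 10 8-(tert-butyldimethylsilyloxy)-11,12,13,15-tetranorlinden-7-en-4-one
Product: 11 8-(tert-butyldimethylsilyloxy)-11,12,13-trinorlindena-4(15),7-diene
Conditions: Ph3PCH3Br, NaHMDS, THF, 0 → 65 °C
Reagents that add atoms: methyltriphenylphosphonium bromide C[P+](c1ccccc1)(c1ccccc1)c1ccccc1.[Br-]
Why: Wittig methylenation of the only carbonyl group, with the TBS enol ether masking the C8 ketone (epimerisation at C5 is without consequence).

Step 7
Reactants: 11 8-(tert-butyldimethylsilyloxy)-11,12,13-trinorlindena-4(15),7-diene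
Product: 12 11,12,13-trinorlindena-4(15),6-dien-8-one
Conditions: IBX·MPO, DMSO, rt
Reagents that add atoms: none
Why: IBX·MPO dehydrogenation of a silyl enol ether (a Saegusa–Ito equivalent) gives the C6=C7 enone regiospecifically, because the enol ether is regiodefined and only C6 carries β-hydrogens.

Step 8
Reactants: 12 11,12,13-trinorlindena-4(15),6-dien-8-one; 13 methyl pyruvate
Product: 15 methyl 11-hydroxy-8-oxolindena-4(15),5-dien-12-oate, via potassium trienolate 14 (not isolated)
Conditions: KHMDS (0.95 equiv), THF, −78 → 0 °C; then 13, −78 °C; AcOH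
Reagents that add atoms: none
Why: Equilibrating deprotonation at the doubly allylic C5–H gives the fully conjugated trienolate, which as an extended enolate adds to the pyruvate ketone at its α-carbon C7 (aldol addition); the two new centres are removed in step 9.

Step 9
Reactants: 15 methyl 11-hydroxy-8-oxolindena-4(15),5-dien-12-oate
Product: 17 lindena-4(15),5,7(11),8-tetraen-12,8-olide, via keto ester 16 (not isolated)
Conditions: CSA (10 mol %), PhMe, 5 Å MS, 70 °C
Reagents that add atoms: none
Why: Acid-catalysed dehydration of the tertiary β-hydroxy ketone and enol-lactonisation of the Z-keto ester (methanol removed by sieves) forms the C8–O–C12 bond of the γ-ylidenebutenolide, the standard pyruvate route to such butenolides.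

Step 10
Reactants: 17 lindena-4(15),5,7(11),8-tetraen-12,8-olide (2 molecules)
Product: 20 (11R,11′R)-15,11′:15′,11-linked bis(lindena-4,6,8-trien-12,8-olide), via quinuclidinium dienolate 18 (not isolated), via open-chain zwitterion 19 (not isolated)
Conditions: quinuclidine (20 mol %), LiClO4 (1 equiv), MeCN (0.5 M), 25–40 °C
Reagents that add atoms: none
Why: Proposed new method: a tertiary-amine relay [6+6] cyclodimerisation in which quinuclidine adds 1,8 to the exocyclic C15 of 17 (C–N bond) to give a lactone dienolate; its C11, whose carboxyl carbon is held syn to C8 by the lactone ring, adds to C15 of a second 17 on the open α-face (reversible vinylogous Michael addition); the resulting C11′ dienolate then displaces the allylic ammonium group by intramolecular SN2, closing the 12-membered ring and releasing the amine; α/α stacking (the β-faces carry CH3-14 and the cyclopropane CH2) gives the C2-symmetric 11R,11′R isomer; the closest known reactions are the Rauhut–Currier dimerisation and the Lewis-base-catalysed allylic alkylation of Morita–Baylis–Hillman carbonates.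

Step 11
Reactants: 20 (11R,11′R)-15,11′:15′,11-linked bis(lindena-4,6,8-trien-12,8-olide)
Product: 22 cycloshizukaol A, via bis-epoxide 21 (not isolated)
Conditions: DMDO, acetone, −20 → 0 °C; then MeOH, K2CO3 (cat.), 0 °C
Reagents that add atoms: dimethyldioxirane CC1(C)OO1; methanol CO
Why: Dioxirane (Prilezhaev-type) epoxidation of the electron-rich enol-lactone C8=C9 bonds from the exposed β-face (the α-faces are buried inside the folded dimer), then methanolysis (transesterification; the C8 hemiketal alkoxide collapses to the ketone and opens the epoxide), which forms four C–O bonds and sets C9 and C9′ with the oxygen retained on C9.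

**Compound list**

1 | (S)-epichlorohydrin | ClC[C@@H]1CO1 | starting material
2 | crotylmagnesium chloride (but-2-en-1-ylmagnesium chloride, THF solution) | CC=CC[Mg]Cl | starting material
3 | (2S)-1-chloro-4-methylhex-5-en-2-ol (epimers at the CH–CH3 carbon) | O[C@H](CCl)CC(C)C=C | intermediate
4 | (2S)-2-(2-methylbut-3-en-1-yl)oxirane (epimers at the CH–CH3 carbon) | C=CC(C)C[C@H]1CO1 | intermediate
5 | (1S,2S,5S)-4-methylbicyclo[3.1.0]hexan-2-ol (OH trans to the cyclopropane CH2; C4 epimers) | O[C@H]1CC(C)[C@@H]2C[C@H]12 | intermediate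
6 | (1S,5S)-4-methylbicyclo[3.1.0]hexan-2-one (C4 epimers) | O=C1CC(C)[C@@H]2C[C@H]12 | intermediate
7 | (1S,5R)-4-methylbicyclo[3.1.0]hex-3-en-2-one | O=C1C=C(C)[C@@H]2C[C@H]12 | intermediate
8 | methyl vinyl ketone | CC(=O)C=C | starting material
9 | 2-(tert-butyldimethylsilyloxy)buta-1,3-diene | C=CC(=C)O[Si](C)(C)C(C)(C)C | intermediate
10 | 8-(tert-butyldimethylsilyloxy)-11,12,13,15-tetranorlinden-7-en-4-one (cis-fused; 5-H, CH3-14 and cyclopropane CH2 all β) | O=C1[C@H]2CC=C(O[Si](C)(C)C(C)(C)C)C[C@@]2(C)[C@@H]2C[C@H]12 | intermediate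
11 | 8-(tert-butyldimethylsilyloxy)-11,12,13-trinorlindena-4(15),7-diene (5βH) | C=C1[C@H]2CC=C(O[Si](C)(C)C(C)(C)C)C[C@@]2(C)[C@@H]2C[C@H]12 | intermediate
12 | 11,12,13-trinorlindena-4(15),6-dien-8-one (5βH) | C=C1[C@H]2C=CC(=O)C[C@@]2(C)[C@@H]2C[C@H]12 | intermediate
13 | methyl pyruvate | COC(=O)C(C)=O | starting material
14 | potassium 11,12,13-trinorlindena-4(15),5,7-trien-8-olate | C=C1C2=CC=C([O-])C[C@@]2(C)[C@@H]2C[C@H]12.[K+] | intermediate
15 | methyl 11-hydroxy-8-oxolindena-4(15),5-dien-12-oate (epimers at C7 and C11) | C=C1C2=CC(C(C)(O)C(=O)OC)C(=O)C[C@@]2(C)[C@@H]2C[C@H]12 | intermediate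
16 | methyl 8-oxolindena-4(15),5,7(11)-trien-12-oate (E/Z) | C=C1C2=CC(=C(C)C(=O)OC)C(=O)C[C@@]2(C)[C@@H]2C[C@H]12 | intermediate
17 | lindena-4(15),5,7(11),8-tetraen-12,8-olide (5,6-didehydrochloranthalactone A) | C=C1C2=CC3=C(C)C(=O)OC3=C[C@@]2(C)[C@@H]2C[C@H]12 | intermediate
18 | 15-(quinuclidinium-1-yl)lindena-4,6,8,11-tetraen-12,8-olide 12-olate (zwitterion) | C(C1=C2C=C3C(=C[C@@]2(C)[C@@H]2C[C@H]12)OC([O-])=C3C)[N+]12CCC(CC1)CC2 | intermediate
19 | open-chain dimer zwitterion (C11–C15′ bond formed, 11R; 15-quinuclidinium on the first half, lactone dienolate on the second) | C(C1=C2C=C3C(=C[C@@]2(C)[C@@H]2C[C@H]12)OC(=O)[C@]3(C)CC1=C2C=C3C(=C[C@@]2(C)[C@@H]2C[C@H]12)OC([O-])=C3C)[N+]12CCC(CC1)CC2 | intermediate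
20 | (11R,11′R)-15,11′:15′,11-linked bis(lindena-4,6,8-trien-12,8-olide) (C2-symmetric bis-enol-lactone, α-faces stacked) | C[C@@]12CC3=C4C=C5C(=C[C@@]4(C)[C@@H]4C[C@H]34)OC(=O)[C@]5(C)CC3=C4C=C1C(=C[C@@]4(C)[C@@H]1C[C@H]31)OC2=O | intermediate
21 | bis(8β,9β-epoxide) of 20 | C[C@@]12CC3=C4C=C5[C@@]6(O[C@@H]6[C@@]4(C)[C@@H]4C[C@H]34)OC(=O)[C@]5(C)CC3=C4C=C1[C@@]5(O[C@@H]5[C@@]4(C)[C@@H]1C[C@H]31)OC2=O | intermediate
22 | cycloshizukaol A | COC(=O)[C@]1(C)CC2=C3C=C(C(=O)[C@H](O)[C@@]3(C)[C@@H]3C[C@H]23)[C@](C)(C(=O)OC)CC2=C3C=C1C(=O)[C@H](O)[C@@]3(C)[C@@H]1C[C@H]21 | target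

**Step count and risks**

Total steps: 11. Longest linear sequence: 10 (steps 1–3 and 5–11; step 4 is a one-step side branch).

Steps most likely to fail:

Step 10 (the proposed new step). The dimerisation may be thermodynamically marginal because the product is a strained, cyclophane-like 12-membered ring. The extended dienolate may also react at C6 instead of C11, and 17 may undergo [4+2] dimerisation or oligomerise. The fallback sets out from 17 and comes back at 20, using only known reaction types and a stoichiometric, irreversible activation. Two equivalents of 17 are treated with one equivalent of thiophenol and catalytic DBU. Thia-1,8-Michael addition gives the 15-phenylthio lactone F3, whose dienolate adds to the second molecule of 17 (vinylogous Michael addition) to give the acyclic dimer sulfide F4, which is isolated and purified. S-Methylation with methyl triflate gives the sulfonium triflate F5. Cesium carbonate at high dilution then effects intramolecular C11′-alkylation with loss of thioanisole, a step that cannot revert, to give 20.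

Step 5. The silylium-type catalyst may open the cyclopropyl enone (cyclopropylcarbinyl cation), or the β,β-disubstituted dienophile may simply not react. The fallback sets out from 7 and comes back at 12, bypassing steps 6 and 7. Enone 7 is heated in toluene without any Lewis acid with the far more reactive (E)-1-dimethylamino-3-(tert-butyldimethylsilyloxy)buta-1,3-diene (Rawal's diene) to give the amino silyl enol ether cycloadduct F1. Wittig methylenation of its ketone gives the methylene compound F2. Dilute aqueous HCl in THF hydrolyses the enol ether and eliminates dimethylamine from the β-amino ketone to give 12.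

Step 11. The dioxirane may attack C4=C5 or C6=C7, or epoxidise C8=C9 from the α-face, anti to CH3-14. The fallback sets out from 20 and comes back at 22, changing oxygen delivery into hydride delivery. If the one-pot sequence gives 9,9′-bis-epi-cycloshizukaol A F6, it is oxidised with Dess–Martin periodinane to the non-enolisable bis(8,9-dione) F7. The non-conjugated C9 ketones are then reduced with NaBH4/CeCl3 at −78 °C from the same exposed face that the oxidant used, which places the hydroxyl groups on the β-face and gives 22.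

**Further compounds**

F1 | step 5 | 6-(dimethylamino)-8-(tert-butyldimethylsilyloxy)-11,12,13,15-tetranorlinden-7-en-4-one (C6 epimers) | O=C1[C@H]2C(N(C)C)C=C(O[Si](C)(C)C(C)(C)C)C[C@@]2(C)[C@@H]2C[C@H]12
F2 | step 5 | 6-(dimethylamino)-8-(tert-butyldimethylsilyloxy)-11,12,13-trinorlindena-4(15),7-diene (C6 epimers) | C=C1[C@H]2C(N(C)C)C=C(O[Si](C)(C)C(C)(C)C)C[C@@]2(C)[C@@H]2C[C@H]12
F3 | step 10 | 15-(phenylthio)lindena-4,6,8-trien-12,8-olide (C11 epimers) | c1ccccc1SCC3=C4C=C5C(=C[C@@]4(C)[C@@H]4C[C@H]34)OC(=O)C5C
F4 | step 10 | acyclic head-to-tail dimer sulfide (C11–C15′ bond, 11R; 15-phenylthio on the first half, 11′-H on the second) | c1ccccc1SCC3=C4C=C5C(=C[C@@]4(C)[C@@H]4C[C@H]34)OC(=O)[C@]5(C)CC3=C4C=C5C(=C[C@@]4(C)[C@@H]4C[C@H]34)OC(=O)C5C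
F5 | step 10 | S-methyl sulfonium triflate of F4 | C[S+](c1ccccc1)CC3=C4C=C5C(=C[C@@]4(C)[C@@H]4C[C@H]34)OC(=O)[C@]5(C)CC3=C4C=C5C(=C[C@@]4(C)[C@@H]4C[C@H]34)OC(=O)C5C.[O-]S(=O)(=O)C(F)(F)F
F6 | step 11 | 9,9′-bis-epi-cycloshizukaol A | COC(=O)[C@]1(C)CC2=C3C=C(C(=O)[C@@H](O)[C@@]3(C)[C@@H]3C[C@H]23)[C@](C)(C(=O)OC)CC2=C3C=C1C(=O)[C@@H](O)[C@@]3(C)[C@@H]1C[C@H]21
F7 | step 11 | 9,9′-dioxo analogue of cycloshizukaol A (bis-8,9-dione) | COC(=O)[C@]1(C)CC2=C3C=C(C(=O)C(=O)[C@@]3(C)[C@@H]3C[C@H]23)[C@](C)(C(=O)OC)CC2=C3C=C1C(=O)C(=O)[C@@]3(C)[C@@H]1C[C@H]21
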